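**Retrosynthetic overview**
1. Enabling feature: on ring A the pyran oxygen O1 (on C8a) and the benzylic carbon C4 (on C4a) are ortho to each other, so O1–C8a–C4a–C4 is a latent o-quinone methide. C3 carries ring B, so C2–C3 can come from an arylacetyl unit (C3 nucleophilic as enolate carbon, C2 electrophilic as acyl carbon).
2. Key disconnection: O1–C2 and C3–C4 together, by a catalytic enantioselective Michael addition–lactonisation (formal [4+2]) between a fluoride-released o-quinone methide and an isothiourea-bound enolate of the ring B arylacetate. This closes the pyran ring (ring C) as a 3-aryl lactone and sets C3.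
3. The lactone C2=O is then reduced to CH2 without breaking O1–C2 (lactol, then ionic hydrogenation). The quinone of ring B is unveiled last, by hydrogenolysis of three benzyl ethers and aerobic oxidation of the 2,3-dimethoxyhydroquinone.
4. Both arenes carry the same 1-carbon-2,5-dioxy-3,4-dimethoxy pattern, so both fragments diverge from one aldehyde, 2,5-dihydroxy-3,4-dimethoxybenzaldehyde. Ring order: A and B are bought as arenes, ring C is formed in the key step, ring B reaches the quinone level last.

Key step: step 10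

Remark on the chemistry: the sense of induction in step 10 is taken from the accepted model for isothiourea-bound (Z)-enolates (1,5-O···S contact, pseudoaxial phenyl, attack on the open face), which predicts the (3S) lactone from (2R,3S)-HyperBTM; if the opposite sense is found, the equally available (2S,3R) catalyst is used.

**Step 1**
Reactants: 1 2-hydroxy-3,4-dimethoxybenzaldehyde
Product: 3 2,5-dihydroxy-3,4-dimethoxybenzaldehyde, via potassium aryl sulfate 2 (not isolated)
Conditions: K2S2O8, aq. KOH, 0 °C → rt; then aq. HCl, 70 °C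
Reagents that add atoms: potassium persulfate [K+].[K+].[O-]S(=O)(=O)OOS(=O)(=O)[O-]
Why: Elbs persulfate oxidation, in which the phenoxide of 1 attacks the peroxide oxygen through its only free activated position C5 (para to the hydroxyl, both ortho positions being substituted) and acid hydrolysis of sulfate 2 frees the second phenol.

**Step 2**
Reactants: 3 2,5-dihydroxy-3,4-dimethoxybenzaldehyde
Product: 4 5-(benzyloxy)-2-hydroxy-3,4-dimethoxybenzaldehyde
Conditions: NaH (2.1 equiv), DMF, 0 °C; BnBr (1.0 equiv), 0 °C → rt; aq. HCl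
Reagents that add atoms: benzyl bromide BrCc1ccccc1
Why: Williamson etherification of the dianion, in which the O5 phenoxide is the more basic and more nucleophilic site while the O2 phenoxide is conjugated with and chelated to the formyl group, so monobenzylation should go to O5.

**Step 3**
Reactants: 4 5-(benzyloxy)-2-hydroxy-3,4-dimethoxybenzaldehyde
Product: 5 5-(benzyloxy)-2-[(tert-butyldimethylsilyl)oxy]-3,4-dimethoxybenzaldehyde
Conditions: TBSCl, imidazole, DMF, rt → 40 °C
Reagents that add atoms: tert-butyldimethylsilyl chloride CC(C)(C)[Si](C)(C)Cl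
Why: Standard imidazole-mediated silylation of the remaining phenol, which masks the future ring oxygen O1 as a fluoride-labile trigger.

**Step 4**
Reactants: 5 5-(benzyloxy)-2-[(tert-butyldimethylsilyl)oxy]-3,4-dimethoxybenzaldehyde
Product: 6 {5-(benzyloxy)-2-[(tert-butyldimethylsilyl)oxy]-3,4-dimethoxyphenyl}methanol
Conditions: NaBH4, MeOH/THF, 0 °C, short reaction time
Reagents that add atoms: none
Why: Chemoselective borohydride reduction of the aldehyde, with low temperature and short contact time limiting O-to-O silyl migration and leaving the aryl silyl and benzyl ethers intact.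

**Step 5**
Reactants: 6 {5-(benzyloxy)-2-[(tert-butyldimethylsilyl)oxy]-3,4-dimethoxyphenyl}methanol
Product: 7 {5-(benzyloxy)-2-[(tert-butyldimethylsilyl)oxy]-3,4-dimethoxyphenyl}methyl acetate
Conditions: Ac2O, pyridine, DMAP (cat.), CH2Cl2, 0 °C → rt
Reagents that add atoms: acetic anhydride CC(=O)OC(C)=O
Why: Acylation of the primary benzylic alcohol gives a storable, non-alkylating o-quinone methide precursor (benzylic acetate as leaving group, aryl silyl ether as trigger).

**Step 6**
Reactants: 3 2,5-dihydroxy-3,4-dimethoxybenzaldehyde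
Product: 8 2,5-bis(benzyloxy)-3,4-dimethoxybenzaldehyde
Conditions: BnBr (2.5 equiv), K2CO3, DMF, 60 °C
Reagents that add atoms: benzyl bromide BrCc1ccccc1
Why: Double Williamson etherification (excess reagent and heat overcome the chelated 2-hydroxyl), which masks the hydroquinone that later becomes the quinone of ring B.

**Step 7**
Reactants: 8 2,5-bis(benzyloxy)-3,4-dimethoxybenzaldehyde
Product: 10 2-[2,5-bis(benzyloxy)-3,4-dimethoxyphenyl]acetonitrile, via tosylvinyl formamide 9 (not isolated)
Conditions: TosMIC, t-BuOK, DME, −40 °C; then MeOH, reflux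
Reagents that add atoms: p-toluenesulfonylmethyl isocyanide [C-]#[N+]CS(=O)(=O)c1ccc(C)cc1
Why: Van Leusen reductive cyanation, in which the TosMIC anion adds to the aldehyde and cyclises to a 4-tosyl-2-oxazoline that opens to formamide 9, from which methanolysis removes the formyl group and sulfinate to give the one-carbon-homologated nitrile.

**Step 8**
Reactants: 10 2-[2,5-bis(benzyloxy)-3,4-dimethoxyphenyl]acetonitrile
Product: 11 2-[2,5-bis(benzyloxy)-3,4-dimethoxyphenyl]acetic acid
Conditions: KOH, EtOH/H2O, reflux; then aq. HCl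
Reagents that add atoms: potassium hydroxide [K+].[OH-]; water O
Why: Base hydrolysis of an arylacetonitrile to the acid, under which benzyl and methyl aryl ethers are stable.

**Step 9**
Reactants: 11 2-[2,5-bis(benzyloxy)-3,4-dimethoxyphenyl]acetic acid
Product: 12 4-nitrophenyl 2-[2,5-bis(benzyloxy)-3,4-dimethoxyphenyl]acetate
Conditions: 4-nitrophenol, DCC, CH2Cl2, 0 °C → rt
Reagents that add atoms: 4-nitrophenol Oc1ccc(cc1)[N+](=O)[O-]
Why: Carbodiimide esterification to a bench-stable activated aryl ester, the usual enolate precursor for aryloxide-assisted isothiourea catalysis (no DMAP, to avoid ketene formation from the α-aryl acid).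

**Step 10**
Reactants: 7 {5-(benzyloxy)-2-[(tert-butyldimethylsilyl)oxy]-3,4-dimethoxyphenyl}methyl acetate; 12 4-nitrophenyl 2-[2,5-bis(benzyloxy)-3,4-dimethoxyphenyl]acetate
Product: 14 (3S)-6-(benzyloxy)-3-[2,5-bis(benzyloxy)-3,4-dimethoxyphenyl]-7,8-dimethoxy-3,4-dihydro-2H-chromen-2-one, via o-quinone methide 13 (not isolated)
Conditions: (2R,3S)-HyperBTM (10 mol%), CsF (2.5 equiv), MeCN, 0 °C → rt (CsF added last)
Reagents that add atoms: none
Why: Fluoride removes the silyl group of 7 and the phenoxide expels acetate to give o-quinone methide 13 at low stationary concentration, while the isothiourea is acylated by 12 and the acyl ammonium ion is deprotonated by the released aryloxide to a (Z)-C1-ammonium enolate; the enolate carbon adds to the methide CH2 (C3–C4 bond, driven by rearomatisation of ring A) and the phenoxide so formed is acylated intramolecularly by the acyl ammonium group (O1–C2 bond), which frees the catalyst. The closest known reaction type is the Lewis-base-catalysed (isothiourea or N-heterocyclic carbene) Michael addition–lactonisation of acyl-derived enolates with oxadienes and with fluoride-released o-quinone methides, a formal [4+2] annulation that gives 3-substituted 3,4-dihydrocoumarins. Ring C is closed stepwise, by intermolecular 1,4-addition followed by 6-exo-trig lactonisation. The C3 stereocentre is set in the C–C bond-forming step under catalyst control: the 1,5-O···S contact fixes the enolate conformation, the pseudoaxial phenyl group of the catalyst shields one face and the methide adds to the other, which should give the (3S) lactone with the (2R,3S) catalyst. The step needs capture of 13 to outrun its self-condensation and the α-aryl stereocentre to survive; slow fluoride-gated release of 13, the absence of any base stronger than fluoride, acetate and 4-nitrophenoxide, and low temperature should secure both.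

**Step 11**
Reactants: 14 (3S)-6-(benzyloxy)-3-[2,5-bis(benzyloxy)-3,4-dimethoxyphenyl]-7,8-dimethoxy-3,4-dihydro-2H-chromen-2-one
Product: 15 (3S)-6-(benzyloxy)-3-[2,5-bis(benzyloxy)-3,4-dimethoxyphenyl]-7,8-dimethoxy-3,4-dihydro-2H-chromen-2-ol (mixture of C2 epimers)
Conditions: i-Bu2AlH (1.2 equiv), CH2Cl2, −78 °C; MeOH, then aq. potassium sodium tartrate
Reagents that add atoms: none
Why: Half-reduction of the aryl lactone at −78 °C stops at the tetrahedral aluminium lactolate, which gives the six-membered lactol on work-up with O1–C2 kept and C3 not enolised under these non-basic conditions.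

**Step 12**
Reactants: 15 (3S)-6-(benzyloxy)-3-[2,5-bis(benzyloxy)-3,4-dimethoxyphenyl]-7,8-dimethoxy-3,4-dihydro-2H-chromen-2-ol
Product: 16 (3S)-6-(benzyloxy)-3-[2,5-bis(benzyloxy)-3,4-dimethoxyphenyl]-7,8-dimethoxy-3,4-dihydro-2H-chromene
Conditions: Et3SiH (5 equiv), BF3·OEt2 (1.5 equiv), CH2Cl2, −78 → −40 °C
Reagents that add atoms: none
Why: Ionic hydrogenation of a lactol, in which BF3 ionises the anomeric C–O bond and the excess silane should reduce the C2 oxocarbenium ion faster than the C3 proton can be lost, so O1–C2 and the C3 configuration are kept.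

**Step 13**
Reactants: 16 (3S)-6-(benzyloxy)-3-[2,5-bis(benzyloxy)-3,4-dimethoxyphenyl]-7,8-dimethoxy-3,4-dihydro-2H-chromene
Product: 18 5-[(3S)-6-hydroxy-7,8-dimethoxy-3,4-dihydro-2H-chromen-3-yl]-2,3-dimethoxycyclohexa-2,5-diene-1,4-dione (CNP0302517.1), via hydroquinone 17 (not isolated)
Conditions: H2 (1 atm), 10% Pd/C, EtOAc/MeOH, rt; then air, rt
Reagents that add atoms: none
Why: Hydrogenolysis removes the three benzyl ethers and the electron-rich 2,3-dimethoxyhydroquinone 17 is then oxidised by O2 on the same Pd/C to the quinone, whereas the ring A phenol has no para-hydroxyl partner and should not be oxidised under these neutral conditions, which also leave C3 untouched.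

**Compound list**
1 | 2-hydroxy-3,4-dimethoxybenzaldehyde | O=Cc1ccc(OC)c(OC)c1O | starting material
2 | potassium 5-formyl-4-hydroxy-2,3-dimethoxyphenyl sulfate | [K+].[O-]S(=O)(=O)Oc1cc(C=O)c(O)c(OC)c1OC | intermediate (not isolated)
3 | 2,5-dihydroxy-3,4-dimethoxybenzaldehyde | O=Cc1cc(O)c(OC)c(OC)c1O | intermediate
4 | 5-(benzyloxy)-2-hydroxy-3,4-dimethoxybenzaldehyde | O=Cc1cc(OCc2ccccc2)c(OC)c(OC)c1O | intermediate
5 | 5-(benzyloxy)-2-[(tert-butyldimethylsilyl)oxy]-3,4-dimethoxybenzaldehyde | O=Cc1cc(OCc2ccccc2)c(OC)c(OC)c1O[Si](C)(C)C(C)(C)C | intermediate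
6 | {5-(benzyloxy)-2-[(tert-butyldimethylsilyl)oxy]-3,4-dimethoxyphenyl}methanol | OCc1cc(OCc2ccccc2)c(OC)c(OC)c1O[Si](C)(C)C(C)(C)C | intermediate
7 | {5-(benzyloxy)-2-[(tert-butyldimethylsilyl)oxy]-3,4-dimethoxyphenyl}methyl acetate | CC(=O)OCc1cc(OCc2ccccc2)c(OC)c(OC)c1O[Si](C)(C)C(C)(C)C | intermediate
8 | 2,5-bis(benzyloxy)-3,4-dimethoxybenzaldehyde | O=Cc1cc(OCc2ccccc2)c(OC)c(OC)c1OCc3ccccc3 | intermediate
9 | N-{2-[2,5-bis(benzyloxy)-3,4-dimethoxyphenyl]-1-(4-methylbenzenesulfonyl)ethenyl}formamide | O=CNC(=Cc1cc(OCc2ccccc2)c(OC)c(OC)c1OCc3ccccc3)S(=O)(=O)c4ccc(C)cc4 | intermediate (not isolated)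
10 | 2-[2,5-bis(benzyloxy)-3,4-dimethoxyphenyl]acetonitrile | N#CCc1cc(OCc2ccccc2)c(OC)c(OC)c1OCc3ccccc3 | intermediate
11 | 2-[2,5-bis(benzyloxy)-3,4-dimethoxyphenyl]acetic acid | OC(=O)Cc1cc(OCc2ccccc2)c(OC)c(OC)c1OCc3ccccc3 | intermediate
12 | 4-nitrophenyl 2-[2,5-bis(benzyloxy)-3,4-dimethoxyphenyl]acetate | O=C(Cc1cc(OCc2ccccc2)c(OC)c(OC)c1OCc3ccccc3)Oc4ccc(cc4)[N+](=O)[O-] | intermediate
13 | 4-(benzyloxy)-2,3-dimethoxy-6-methylidenecyclohexa-2,4-dien-1-one | C=C1C=C(OCc2ccccc2)C(OC)=C(OC)C1=O | intermediate (not isolated)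
14 | (3S)-6-(benzyloxy)-3-[2,5-bis(benzyloxy)-3,4-dimethoxyphenyl]-7,8-dimethoxy-3,4-dihydro-2H-chromen-2-one | O=C1Oc2c(OC)c(OC)c(OCc3ccccc3)cc2C[C@H]1c4cc(OCc5ccccc5)c(OC)c(OC)c4OCc6ccccc6 | intermediate
15 | (3S)-6-(benzyloxy)-3-[2,5-bis(benzyloxy)-3,4-dimethoxyphenyl]-7,8-dimethoxy-3,4-dihydro-2H-chromen-2-ol (C2 epimers) | OC1Oc2c(OC)c(OC)c(OCc3ccccc3)cc2C[C@H]1c4cc(OCc5ccccc5)c(OC)c(OC)c4OCc6ccccc6 | intermediate
16 | (3S)-6-(benzyloxy)-3-[2,5-bis(benzyloxy)-3,4-dimethoxyphenyl]-7,8-dimethoxy-3,4-dihydro-2H-chromene | C1Oc2c(OC)c(OC)c(OCc3ccccc3)cc2C[C@H]1c4cc(OCc5ccccc5)c(OC)c(OC)c4OCc6ccccc6 | intermediate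
17 | 2-[(3S)-6-hydroxy-7,8-dimethoxy-3,4-dihydro-2H-chromen-3-yl]-5,6-dimethoxybenzene-1,4-diol | C1Oc2c(OC)c(OC)c(O)cc2C[C@H]1c3cc(O)c(OC)c(OC)c3O | intermediate (not isolated)
18 | 5-[(3S)-6-hydroxy-7,8-dimethoxy-3,4-dihydro-2H-chromen-3-yl]-2,3-dimethoxycyclohexa-2,5-diene-1,4-dione | COC1=C(OC)C(=O)C([C@H]2COc3c(cc(O)c(OC)c3OC)C2)=CC1=O | target

**Step count**
Total steps: 13. Longest linear sequence: 9 steps (steps 1, 6, 7, 8, 9, 10, 11, 12, 13; the branch through steps 1–5 is equally long).

**Steps most likely to fail**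

Step 10. The enantiopurity may be eroded by an uncatalysed enolate or ketene pathway and by deprotonation of the α-aryl lactone by fluoride or aryloxide, and the o-quinone methide may self-condense before it is captured. The fallback replaces catalyst control by auxiliary control and builds the two bonds in separate operations; it sets out from acid 11 (with alcohol 6 as the second component) and comes back at lactone 14. Acid 11 is coupled with (S)-4-benzyl-1,3-oxazolidin-2-one (DCC, DMAP cat., CH2Cl2) to give (4S)-4-benzyl-3-{2-[2,5-bis(benzyloxy)-3,4-dimethoxyphenyl]acetyl}-1,3-oxazolidin-2-one F1. Alcohol 6 is converted (CBr4, PPh3, CH2Cl2, 0 °C) into [4-(benzyloxy)-2-(bromomethyl)-5,6-dimethoxyphenoxy](tert-butyl)dimethylsilane F2, used at once. Evans alkylation of the sodium enolate of F1 (NaN(SiMe3)2, THF, −78 °C) with F2, on the face away from the auxiliary benzyl group, should give (4S)-4-benzyl-3-[(2S)-3-{5-(benzyloxy)-2-[(tert-butyldimethylsilyl)oxy]-3,4-dimethoxyphenyl}-2-[2,5-bis(benzyloxy)-3,4-dimethoxyphenyl]propanoyl]-1,3-oxazolidin-2-one F3. Buffered desilylation (Bu4NF, AcOH, THF, 0 °C) then frees the phenol, which lactonises on the imide carbonyl with loss of the auxiliary to give 14.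

Step 12. The oxocarbenium ion may lose the C3 proton to give the 3-aryl-4H-chromene, and reprotonation and reduction of this enol ether would scramble C3. The fallback avoids the cation by a radical deoxygenation; it sets out from lactol 15 and comes back at 16. Acylation of 15 with O-phenyl chlorothionoformate (pyridine, DMAP cat., CH2Cl2, 0 °C) should give O-[(3S)-6-(benzyloxy)-3-[2,5-bis(benzyloxy)-3,4-dimethoxyphenyl]-7,8-dimethoxy-3,4-dihydro-2H-chromen-2-yl] O-phenyl carbonothioate F4. Barton–McCombie reduction (Bu3SnH, AIBN, toluene, 80 °C) then passes through a C2 radical that cannot epimerise C3 and gives 16.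

Step 1. Conversion may stay low, and the formyl group and the hydroquinone product may be oxidised further in alkaline persulfate. The fallback introduces the oxygen through a halide; it sets out from 1 and comes back at 3. Bromination para to the hydroxyl (NBS, MeCN, 0 °C) should give 5-bromo-2-hydroxy-3,4-dimethoxybenzaldehyde F5, and copper-catalysed hydroxylation of the aryl bromide (CuI, 1,10-phenanthroline, KOH, DMSO/H2O, 100 °C) gives 3.

**Further compounds**
F1 | step 10 | (4S)-4-benzyl-3-{2-[2,5-bis(benzyloxy)-3,4-dimethoxyphenyl]acetyl}-1,3-oxazolidin-2-one | O=C1OC[C@H](Cc2ccccc2)N1C(=O)Cc3cc(OCc4ccccc4)c(OC)c(OC)c3OCc5ccccc5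
F2 | step 10 | [4-(benzyloxy)-2-(bromomethyl)-5,6-dimethoxyphenoxy](tert-butyl)dimethylsilane | BrCc1cc(OCc2ccccc2)c(OC)c(OC)c1O[Si](C)(C)C(C)(C)C
F3 | step 10 | (4S)-4-benzyl-3-[(2S)-3-{5-(benzyloxy)-2-[(tert-butyldimethylsilyl)oxy]-3,4-dimethoxyphenyl}-2-[2,5-bis(benzyloxy)-3,4-dimethoxyphenyl]propanoyl]-1,3-oxazolidin-2-one | O=C1OC[C@H](Cc2ccccc2)N1C(=O)[C@@H](Cc3cc(OCc4ccccc4)c(OC)c(OC)c3O[Si](C)(C)C(C)(C)C)c5cc(OCc6ccccc6)c(OC)c(OC)c5OCc7ccccc7
F4 | step 12 | O-[(3S)-6-(benzyloxy)-3-[2,5-bis(benzyloxy)-3,4-dimethoxyphenyl]-7,8-dimethoxy-3,4-dihydro-2H-chromen-2-yl] O-phenyl carbonothioate | S=C(Oc1ccccc1)OC2Oc3c(OC)c(OC)c(OCc4ccccc4)cc3C[C@H]2c5cc(OCc6ccccc6)c(OC)c(OC)c5OCc7ccccc7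
F5 | step 1 | 5-bromo-2-hydroxy-3,4-dimethoxybenzaldehyde | O=Cc1cc(Br)c(OC)c(OC)c1O
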